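**Late plateaus.** Late in larch, target read 48.3% at 8.00 h and 48.9% at 12.0 h. Birch ended lower than alder, although both held the same 5.7 mM of protic impurity, so I read the plateau as showing, in part, how much starting material got past the impurity.

| flask | starting material | first nucleophile | second nucleophile | protic impurity | remark | time |
|---|---|---|---|---|---|---|
| larch | 0.019 M | 2 equiv | 1.1 equiv | 5.7 mM | run made earlier |  |
| birch | 0.013 M | 2 equiv | 1.1 equiv | 5.7 mM | run made earlier |  |
| alder | 0.028 M | 2 equiv | 1.1 equiv | 5.7 mM | run made earlier |  |
| oak | 0.019 M | 3 equiv | 1.1 equiv | 5.7 mM | run made earlier |  |
| zeta | 0.019 M | 2.00 equiv | 1.10 equiv (fed, over 16.0 h) | 5.70 mM | all but second nucleophile at the start; second nucleophile goes in evenly over 16.0 h, the run ends at 20 h | 20 h |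
| eta | 0.019 M | 2.00 equiv | 1.10 equiv | 5.70 mM | everything together in a closed stirred flask, run for 20 h | 20 h |
| theta | 0.019 M | 2.00 equiv | 1.10 equiv | 5.70 mM | one stirred flow tank at steady state, fed with the mixture as stated, mean residence time 200 h |  |
| epsilon | 0.019 M | 2.00 equiv | 1.10 equiv | 5.70 mM | a single well-mixed tank run continuously and read at steady state, 20 h in it on average |  |

| run | time / h | target / % |
|---|---|---|
| larch | 1.00 | 21.8 |
| larch | 1.33 | 27.1 |
| larch | 2.00 | 33.1 |
| larch | 3.00 | 40.1 |
| larch | 5.00 | 45.9 |
| larch | 8.00 | 48.3 |
| larch | 12.0 | 48.9 |
| birch | 1.50 | 26.8 |
| birch | 3.00 | 36.0 |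
| birch | 5.00 | 40.8 |
| birch | 6.00 | 40.6 |
| birch | 8.00 | 41.7 |
| birch | 10.0 | 41.6 |
| birch | 12.0 | 43.3 |
| alder | 1.50 | 30.5 |
| alder | 3.00 | 43.6 |
| alder | 5.00 | 51.6 |
| alder | 6.00 | 52.1 |
| alder | 8.00 | 54.3 |
| alder | 10.0 | 55.0 |
| alder | 12.0 | 54.7 |
| oak | 2.50 | 42.1 |
| oak | 5.00 | 51.3 |
| oak | 8.00 | 54.5 |
| oak | 10.0 | 54.5 |
| oak | 12.0 | 54.8 |

(each reading ± 0.5 percentage points)

- the stated concentrations are those of everything mixed, before any reaction; amounts are the same in each set-up
- what may be going on: second nucleophile + intermediate -> other capture product; starting material + protic impurity -> quenched substrate; first nucleophile + intermediate -> target; starting material -> intermediate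
- the feed brings no volume worth counting
- the earlier runs were made in a closed, stirred flask

* the set-up with the highest amount of target at the outlet or at the end, in percent of the starting material put in ("none" if the first two lie within 2 percentage points) (zeta / eta / theta / epsilon / none)
* amount of target at the outlet or at the end, in percent of the starting material put in, zeta
* amount of target at the outlet or at the end, in percent of the starting material put in, eta
* amount of target at the outlet or at the end, in percent of the starting material put in, theta
* amount of target at the outlet or at the end, in percent of the starting material put in, epsilon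

**First instants.** Starting material either turns into intermediate by itself or meets protic impurity. I compared the two with the quench constant κ, the forward rate constant over the quench rate constant, a concentration. The forward share at any moment is κ/(κ + c(protic impurity)).

**The middle.** Intermediate is then caught by first or second nucleophile. Oak against larch gave me a reading of the selectivity factor, 0.867, so at larch's charge I read target's part of the captures as 67.7%.

**The end.** Over a closed run taken until starting material is gone, the same ratio holds with the logarithmic mean of c(protic impurity), which is its drop divided by the logarithm of its fall. Birch's late mean of 42.2% gave a forward share of 62.3%, so c(protic impurity) ended near 0.803 mM and κ read 4.14 mM. With that, larch began at a forward share of 42.1%, and its plateau implies 72.2% overall. Zeta charges starting material and impurity as larch does, so I expected that same share there, with dosing changing the capture.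

**The forecast.** It chose zeta: zeta 67% (63% to 71%), eta 49%, theta 52%, epsilon 47.5%. Its ground for zeta was that “the slow feed keeps second nucleophile low while most intermediate forms”.

**The result.** The best was zeta: zeta 67.0%, eta 48.9%, theta 51.7%, epsilon 47.7%.

    second nucleophile + intermediate → other capture product (k = 7.23 M⁻¹ min⁻¹)
    starting material + protic impurity → quenched substrate (k = 2.25 M⁻¹ min⁻¹)
    first nucleophile + intermediate → target (k = 9.16 M⁻¹ min⁻¹)
    starting material → intermediate (k = 0.00836 min⁻¹)

**Why zeta won.** Zeta beat eta because of the slow dosing of second nucleophile, part of the picture: without it zeta gave 48.9% rather than 67.0%, and 89% of zeta's making of intermediate was behind by 4.00 h, with a quarter of the feed in. In epsilon, capture by second nucleophile cost 22 percentage points, part of the shortfall: without that loss, epsilon gave 69.4% rather than 47.7%. With 2.7% of zeta's impurity left, κ gives a forward share of 73.0%; target plus other capture product came to 70.8%.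

**Neighbour flask.** With 0.023 M of protic impurity in zeta's recipe, κ put the end c(protic impurity) near 9.24 mM and the forward share at 21.5%. That flask gave 20.4% of target.

Readings and results stem from a simulated flask from invented constants; noise was put on by code.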